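Ring A is read as a hexasubstituted resorcinol made from two open-chain esters: its C5–C6–C1 triad (C-methyl, C–OH and the acyl-bearing carbon) is methyl 3-oxopentanoate, and its C2–C3–C4 triad (C-methyl, bridge carbon and C–O) is a buta-2,3-dienoate whose α-carbon already carries the CH2 bridge and benzyl-protected ring B. One base-mediated Michael–Claisen sequence forms C1–C2 and C4–C5, closes ring A and places all six substituents; the C1 ester later becomes the butanoyl group. The allenoate comes from methylphloroglucinol by benzylation, formylation, reduction and ylide alkylation–ketene olefination; methylation, ester-to-ketone conversion, hydrogenolysis and ring B acylation complete the synthesis.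

Key step: step 6

Remark: ring A is numbered C1 (butanoyl carbon) to C6 (hydroxyl carbon) and ring B C1' (bridge carbon) to C6'; the target has no stereocentre, and the single racemic centres of 8 and 13 disappear in the following operation.

Step 1
Reactants: 1 2-methylbenzene-1,3,5-triol (methylphloroglucinol)
Product: 2 1,3,5-tris(benzyloxy)-2-methylbenzene
Conditions: BnBr (3.3 equiv), K2CO3, DMF, rt to 50 °C
Reagents that add atoms: benzyl bromide, BrCc1ccccc1
Why: Williamson etherification, in which carbonate in a dipolar aprotic solvent keeps the phenoxides O-nucleophilic, so the three hydroxyls should be benzylated with little C-benzylation of the ring.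

Step 2
Reactants: 2 1,3,5-tris(benzyloxy)-2-methylbenzene
Product: 4 2,4,6-tris(benzyloxy)-3-methylbenzaldehyde, via iminium salt 3 (not isolated)
Conditions: POCl3, DMF, 0 °C to 40 °C; then ice, aq. NaOH to pH 8
Reagents that add atoms: N,N-dimethylformamide, CN(C)C=O; water, O
Why: Vilsmeier–Haack formylation, in which the two open ring positions are equivalent and each is activated by three alkoxy groups, while the iminium salt 3 shuts the ring down against a second attack before it is hydrolysed to the aldehyde.

Step 3
Reactants: 4 2,4,6-tris(benzyloxy)-3-methylbenzaldehyde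
Product: 5 [2,4,6-tris(benzyloxy)-3-methylphenyl]methanol
Conditions: NaBH4, THF–MeOH, 0 °C
Reagents that add atoms: none
Why: Borohydride reduction of an aryl aldehyde, which leaves the benzyl ethers untouched.

Step 4
Reactants: 5 [2,4,6-tris(benzyloxy)-3-methylphenyl]methanol; 6 methyl (triphenylphosphoranylidene)acetate
Product: 8 {1-methoxy-1-oxo-3-[2,4,6-tris(benzyloxy)-3-methylphenyl]propan-2-yl}triphenylphosphonium chloride (racemic), via benzylic chloride 7 (not isolated)
Conditions: SOCl2 (1.05 equiv), pyridine (1.1 equiv), toluene–CH2Cl2, –20 °C; cold filtration; then 6 (1.0 equiv), 50 °C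
Reagents that add atoms: thionyl chloride, O=S(Cl)Cl
Why: Chlorination of a very electron-rich benzylic alcohol through its chlorosulfite under pyridine buffering, followed at once by C-alkylation of the ester-stabilised phosphorus ylide (ylide alkylation), which should be fast because the tris(alkoxy)benzyl chloride ionises easily and which, with one equivalent of ylide, should rest at the alkylated phosphonium salt, a stable solid.

Step 5
Reactants: 8 {1-methoxy-1-oxo-3-[2,4,6-tris(benzyloxy)-3-methylphenyl]propan-2-yl}triphenylphosphonium chloride; 9 acetyl chloride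
Product: 11 methyl 2-{[2,4,6-tris(benzyloxy)-3-methylphenyl]methyl}buta-2,3-dienoate, via phosphorus ylide 10 (not isolated)
Conditions: Et3N (2.2 equiv), CH2Cl2, 0 °C; then 9 (1.1 equiv) dropwise, 0 °C to rt
Reagents that add atoms: none
Why: Triethylamine frees ylide 10 from the salt and generates ketene from acetyl chloride, and Wittig olefination of the ketene carbonyl by the ylide should give the 2-substituted buta-2,3-dienoate with loss of Ph3PO.

Step 6
Reactants: 11 methyl 2-{[2,4,6-tris(benzyloxy)-3-methylphenyl]methyl}buta-2,3-dienoate; 12 methyl 3-oxopentanoate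
Product: 14 methyl 2,4-dihydroxy-3,6-dimethyl-5-{[2,4,6-tris(benzyloxy)-3-methylphenyl]methyl}benzoate, via Michael adduct enolate 13 (not isolated)
Conditions: 12 (1.1 equiv), NaH (1.1 equiv), THF, 0 °C; then 11, 0 °C to rt; then LiN(iPr)2 (2.5 equiv), –78 to 0 °C; aq. HCl
Reagents that add atoms: none
Why: The sodium enolate of 12 can react only at its α-carbon, which adds to the central sp carbon of allenoate 11 (Michael addition, bond C1–C2); proton transfer then gives the stabilised 2-acylglutaconate enolate 13, in which the former allene CH2 has become the C2 methyl. LiN(iPr)2 next removes a proton from the ethyl CH2 beside the ketone, and this γ-carbanion attacks the ester carbonyl inherited from the allenoate in a 6-(enolendo)-exo-trig Dieckmann-type Claisen closure (bond C4–C5), after which loss of methoxide and enolisation give the aromatic ring. The closest known reaction type is the base-mediated Michael–Claisen (3+3) annulation of acetoacetate anions and dianions with alkynoates and allenoates to orsellinates. No stereocentre is formed, and the alkene geometry of 13 does not matter because the delocalised anion can turn about the C2–C3 bond into the U-shape needed for closure. The step needs the α-carbon and not the γ-carbon of the ketoester to bond to the allene, which is secured by finishing the Michael addition on the monoanion before any dianion exists (a preformed dianion would add through its γ-carbon and lead to the isomeric 2,6-dihydroxy-3,4-dimethylbenzoate). It also needs ring closure through carbon and not through the enolate oxygen (which would give a 2-pyranone), which is secured by generating the γ-carbanion at low temperature, a far stronger nucleophile than the enolate oxygen.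

Step 7
Reactants: 14 methyl 2,4-dihydroxy-3,6-dimethyl-5-{[2,4,6-tris(benzyloxy)-3-methylphenyl]methyl}benzoate
Product: 15 methyl 2-hydroxy-4-methoxy-3,6-dimethyl-5-{[2,4,6-tris(benzyloxy)-3-methylphenyl]methyl}benzoate
Conditions: MeI (1.1 equiv), K2CO3 (1.2 equiv), acetone, rt to 40 °C
Reagents that add atoms: iodomethane, CI
Why: Williamson methylation, selective because the C6 hydroxyl is held in a hydrogen bond to the ester carbonyl, so carbonate should ionise only the C4 hydroxyl (para to the ester), which is then methylated.

Step 8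
Reactants: 15 methyl 2-hydroxy-4-methoxy-3,6-dimethyl-5-{[2,4,6-tris(benzyloxy)-3-methylphenyl]methyl}benzoate
Product: 16 2-hydroxy-4-methoxy-3,6-dimethyl-5-{[2,4,6-tris(benzyloxy)-3-methylphenyl]methyl}benzoic acid
Conditions: KOH (excess), DMSO–H2O, 90 °C; then 1 M HCl, 0 °C, to pH 3
Reagents that add atoms: potassium hydroxide, [K+].[OH-]
Why: Saponification of a methyl ester, for which hydroxide in aqueous DMSO is reactive enough even at a di-ortho-substituted benzoate, with cold acidification to keep the salicylic-type acid from decarboxylating.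

Step 9
Reactants: 16 2-hydroxy-4-methoxy-3,6-dimethyl-5-{[2,4,6-tris(benzyloxy)-3-methylphenyl]methyl}benzoic acid
Product: 18 1-(2-hydroxy-4-methoxy-3,6-dimethyl-5-{[2,4,6-tris(benzyloxy)-3-methylphenyl]methyl}phenyl)butan-1-one, via trilithium gem-diolate 17 (not isolated)
Conditions: n-PrLi (4 equiv), THF, –78 to 0 °C; inverse quench into cold aq. HCl
Reagents that add atoms: n-propyllithium, [Li]CCC
Why: Addition of an organolithium to a lithium carboxylate, in which two equivalents deprotonate the acid and the phenol and a third adds to give the gem-diolate 17, which cannot collapse to a ketone before the acidic quench, so over-addition to a tertiary alcohol is excluded.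

Step 10
Reactants: 18 1-(2-hydroxy-4-methoxy-3,6-dimethyl-5-{[2,4,6-tris(benzyloxy)-3-methylphenyl]methyl}phenyl)butan-1-one
Product: 19 1-(2-hydroxy-4-methoxy-3,6-dimethyl-5-[(2,4,6-trihydroxy-3-methylphenyl)methyl]phenyl)butan-1-one
Conditions: H2 (1 atm), 10% Pd/C, EtOAc–MeOH, rt; handled under argon
Reagents that add atoms: none
Why: Hydrogenolysis of aryl benzyl ethers on palladium, under which the hindered, chelated aryl ketone and the diarylmethane bond should not be reduced at atmospheric pressure and room temperature.

Step 11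
Reactants: 19 1-(2-hydroxy-4-methoxy-3,6-dimethyl-5-[(2,4,6-trihydroxy-3-methylphenyl)methyl]phenyl)butan-1-one
Product: 21 1-(3-{[3-butanoyl-4-hydroxy-6-methoxy-2,5-dimethylphenyl]methyl}-2,4,6-trihydroxy-5-methylphenyl)butan-1-one (target), via ketiminium chloride 20 (not isolated)
Conditions: PrCN (3 equiv), ZnCl2 (0.3 equiv), HCl (g), Et2O, 0 °C; then H2O, 90 °C
Reagents that add atoms: butanenitrile, CCCC#N; water, O
Why: Houben–Hoesch acylation, in which the only unsubstituted aromatic carbon of the molecule, C5' of the phloroglucinol ring B, attacks the nitrilium species at low temperature (ring A being fully substituted and deactivated), and the ketiminium salt 20 is hydrolysed to the butanoyl group on warming in water.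

Compound list

1 | 2-methylbenzene-1,3,5-triol (methylphloroglucinol) | Cc1c(O)cc(O)cc1O | starting material
2 | 1,3,5-tris(benzyloxy)-2-methylbenzene | Cc1c(OCc2ccccc2)cc(OCc2ccccc2)cc1OCc1ccccc1 | intermediate
3 | {[2,4,6-tris(benzyloxy)-3-methylphenyl]methylidene}dimethylammonium dichlorophosphate (formed in the flask) | C[N+](C)=Cc1c(OCc2ccccc2)c(C)c(OCc2ccccc2)cc1OCc1ccccc1.[O-]P(=O)(Cl)Cl | intermediate
4 | 2,4,6-tris(benzyloxy)-3-methylbenzaldehyde | O=Cc1c(OCc2ccccc2)c(C)c(OCc2ccccc2)cc1OCc1ccccc1 | intermediate
5 | [2,4,6-tris(benzyloxy)-3-methylphenyl]methanol | OCc1c(OCc2ccccc2)c(C)c(OCc2ccccc2)cc1OCc1ccccc1 | intermediate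
6 | methyl (triphenylphosphoranylidene)acetate | COC(=O)C=P(c1ccccc1)(c1ccccc1)c1ccccc1 | starting material
7 | 1,3,5-tris(benzyloxy)-2-(chloromethyl)-4-methylbenzene (formed in the flask) | ClCc1c(OCc2ccccc2)c(C)c(OCc2ccccc2)cc1OCc1ccccc1 | intermediate
8 | {1-methoxy-1-oxo-3-[2,4,6-tris(benzyloxy)-3-methylphenyl]propan-2-yl}triphenylphosphonium chloride (racemic) | COC(=O)C(Cc1c(OCc2ccccc2)c(C)c(OCc2ccccc2)cc1OCc1ccccc1)[P+](c1ccccc1)(c1ccccc1)c1ccccc1.[Cl-] | intermediate
9 | acetyl chloride | CC(=O)Cl | starting material
10 | methyl 3-[2,4,6-tris(benzyloxy)-3-methylphenyl]-2-(triphenylphosphoranylidene)propanoate (formed in the flask) | COC(=O)C(Cc1c(OCc2ccccc2)c(C)c(OCc2ccccc2)cc1OCc1ccccc1)=P(c1ccccc1)(c1ccccc1)c1ccccc1 | intermediate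
11 | methyl 2-{[2,4,6-tris(benzyloxy)-3-methylphenyl]methyl}buta-2,3-dienoate | C=C=C(Cc1c(OCc2ccccc2)c(C)c(OCc2ccccc2)cc1OCc1ccccc1)C(=O)OC | intermediate
12 | methyl 3-oxopentanoate | CCC(=O)CC(=O)OC | starting material
13 | dimethyl 3-methyl-4-propanoyl-2-{[2,4,6-tris(benzyloxy)-3-methylphenyl]methyl}pent-2-enedioate (present in the flask as its sodium enolate; alkene geometry not fixed, racemic at C4) | CCC(=O)C(C(=O)OC)C(C)=C(Cc1c(OCc2ccccc2)c(C)c(OCc2ccccc2)cc1OCc1ccccc1)C(=O)OC | intermediate
14 | methyl 2,4-dihydroxy-3,6-dimethyl-5-{[2,4,6-tris(benzyloxy)-3-methylphenyl]methyl}benzoate | COC(=O)c1c(C)c(Cc2c(OCc3ccccc3)c(C)c(OCc3ccccc3)cc2OCc2ccccc2)c(O)c(C)c1O | intermediate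
15 | methyl 2-hydroxy-4-methoxy-3,6-dimethyl-5-{[2,4,6-tris(benzyloxy)-3-methylphenyl]methyl}benzoate | COC(=O)c1c(C)c(Cc2c(OCc3ccccc3)c(C)c(OCc3ccccc3)cc2OCc2ccccc2)c(OC)c(C)c1O | intermediate
16 | 2-hydroxy-4-methoxy-3,6-dimethyl-5-{[2,4,6-tris(benzyloxy)-3-methylphenyl]methyl}benzoic acid | OC(=O)c1c(C)c(Cc2c(OCc3ccccc3)c(C)c(OCc3ccccc3)cc2OCc2ccccc2)c(OC)c(C)c1O | intermediate
17 | trilithium 1-(4-methoxy-3,6-dimethyl-2-oxido-5-{[2,4,6-tris(benzyloxy)-3-methylphenyl]methyl}phenyl)butane-1,1-bis(olate) (formed in the flask) | [Li+].[Li+].[Li+].CCCC([O-])([O-])c1c(C)c(Cc2c(OCc3ccccc3)c(C)c(OCc3ccccc3)cc2OCc2ccccc2)c(OC)c(C)c1[O-] | intermediate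
18 | 1-(2-hydroxy-4-methoxy-3,6-dimethyl-5-{[2,4,6-tris(benzyloxy)-3-methylphenyl]methyl}phenyl)butan-1-one | CCCC(=O)c1c(C)c(Cc2c(OCc3ccccc3)c(C)c(OCc3ccccc3)cc2OCc2ccccc2)c(OC)c(C)c1O | intermediate
19 | 1-(2-hydroxy-4-methoxy-3,6-dimethyl-5-[(2,4,6-trihydroxy-3-methylphenyl)methyl]phenyl)butan-1-one | CCCC(=O)c1c(C)c(Cc2c(O)c(C)c(O)cc2O)c(OC)c(C)c1O | intermediate
20 | 1-(3-{[3-butanoyl-4-hydroxy-6-methoxy-2,5-dimethylphenyl]methyl}-2,4,6-trihydroxy-5-methylphenyl)butan-1-iminium chloride (formed in the flask) | CCCC(=[NH2+])c1c(O)c(C)c(O)c(Cc2c(C)c(C(=O)CCC)c(O)c(C)c2OC)c1O.[Cl-] | intermediate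
21 | 1-(3-{[3-butanoyl-4-hydroxy-6-methoxy-2,5-dimethylphenyl]methyl}-2,4,6-trihydroxy-5-methylphenyl)butan-1-one | CCCC(=O)c1c(C)c(Cc2c(O)c(C)c(O)c(C(=O)CCC)c2O)c(OC)c(C)c1O | target

Total step count: 11.
Longest linear sequence: 11 steps, from 1 to 21; compounds 6, 9 and 12 are purchased.

Steps most likely to fail

Step 6. The ring may close through oxygen to a lactone instead of through carbon. The amide base may also be consumed at the vinylogous methyl or benzylic positions, so that the γ-carbanion never forms, and the Michael addition to the hindered allenoate may be slow. The fallback sets out from 5 and comes back to the route at 14. The bridge would be made by Friedel–Crafts benzylation: purchased methyl 2,4-dihydroxy-3,6-dimethylbenzoate (COC(=O)c1c(C)cc(O)c(C)c1O) is used in excess with catalytic p-toluenesulfonic acid in CH2Cl2 at 0 °C, and alcohol 5 is added slowly. The tris(benzyloxy)benzyl cation should attack the only free ring carbon of the resorcinol ester, ortho and para to its two hydroxyls, and give 14 directly with loss of water. Slow addition to excess ester is meant to outrun self-alkylation of 5. This fallback makes no compound outside the compound list (F0).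

Step 9. Addition to the hindered, doubly charged carboxylate may stall, and the alkyllithium may instead metalate the benzyl ethers and trigger their rearrangement. The saponification before it may also be slow or lose CO2 on acidification. The fallback sets out from 15, so it bypasses step 8 as well, and comes back at 18. LiAlH4 in THF at 0 °C should reduce the ester to 2-(hydroxymethyl)-5-methoxy-3,6-dimethyl-4-{[2,4,6-tris(benzyloxy)-3-methylphenyl]methyl}phenol F1. MnO2 in CH2Cl2 should oxidise the benzylic alcohol to 2-hydroxy-4-methoxy-3,6-dimethyl-5-{[2,4,6-tris(benzyloxy)-3-methylphenyl]methyl}benzaldehyde F2. PrMgBr (2.5 equiv, THF, 0 °C) should add to the aldehyde to give racemic 2-(1-hydroxybutyl)-5-methoxy-3,6-dimethyl-4-{[2,4,6-tris(benzyloxy)-3-methylphenyl]methyl}phenol F3, and a second MnO2 oxidation should give ketone 18.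

Step 11. Acid may cleave or scramble the diarylmethane bridge of the electron-rich triol, the triol may oxidise in air, or acylation at the flanked position may stay incomplete. The fallback sets out from 18 and comes back at 21. Ring B would be acylated while still benzylated: the mixed anhydride from butanoic acid and (CF3CO)2O in CH2Cl2 at 0 °C to rt should acylate the only free position of the tris(benzyloxy) ring (Friedel–Crafts acylation) to give 1-(2,4,6-tris(benzyloxy)-3-{[3-butanoyl-4-hydroxy-6-methoxy-2,5-dimethylphenyl]methyl}-5-methylphenyl)butan-1-one F4. Any ester formed at the ring A phenol would be removed by brief K2CO3 in MeOH. Hydrogenolysis (H2, 10% Pd/C, EtOAc) would then give 21 as a last, neutral step.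

Further compounds

F0 | step 6 | none | none
F1 | step 9 | 2-(hydroxymethyl)-5-methoxy-3,6-dimethyl-4-{[2,4,6-tris(benzyloxy)-3-methylphenyl]methyl}phenol | OCc1c(C)c(Cc2c(OCc3ccccc3)c(C)c(OCc3ccccc3)cc2OCc2ccccc2)c(OC)c(C)c1O
F2 | step 9 | 2-hydroxy-4-methoxy-3,6-dimethyl-5-{[2,4,6-tris(benzyloxy)-3-methylphenyl]methyl}benzaldehyde | O=Cc1c(C)c(Cc2c(OCc3ccccc3)c(C)c(OCc3ccccc3)cc2OCc2ccccc2)c(OC)c(C)c1O
F3 | step 9 | 2-(1-hydroxybutyl)-5-methoxy-3,6-dimethyl-4-{[2,4,6-tris(benzyloxy)-3-methylphenyl]methyl}phenol (racemic) | CCCC(O)c1c(C)c(Cc2c(OCc3ccccc3)c(C)c(OCc3ccccc3)cc2OCc2ccccc2)c(OC)c(C)c1O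
F4 | step 11 | 1-(2,4,6-tris(benzyloxy)-3-{[3-butanoyl-4-hydroxy-6-methoxy-2,5-dimethylphenyl]methyl}-5-methylphenyl)butan-1-one | CCCC(=O)c1c(C)c(Cc2c(OCc3ccccc3)c(C)c(OCc3ccccc3)c(C(=O)CCC)c2OCc2ccccc2)c(OC)c(C)c1O
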